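**Small charge first.** Take autumn's flask, 3.1 mM of starting complex at −10 °C, and midnight's, 16 mM at 10 °C, and use them to judge four flasks that get the same 0.700 equiv of incoming ligand, the limiting reagent.

| setting | autumn | midnight | Saturday's | Thursday's | Tuesday's | Monday's |
|---|---|---|---|---|---|---|
| starting complex | 3.1 mM (in portions, 2) | 16 mM (in portions, 2) | 20 mM (in portions, 2) | 5.0 mM (in portions, 2) | 20 mM (in portions, 2) | 5.0 mM (in portions, 2) |
| incoming ligand | 0.70 equiv | 0.70 equiv | 0.700 equiv | 0.700 equiv | 0.700 equiv | 0.700 equiv |
| leaving ligand | 0.50 equiv | 0.50 equiv | 0.500 equiv | 0.500 equiv | 0.500 equiv | 0.500 equiv |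
| temperature | −10 °C | 10 °C | 25 °C | 25 °C | −5 °C | −5 °C |
| remark | run made earlier; portions every 1.0 min | run made earlier; portions every 1.0 min | the portions of starting complex follow each other after 1.0 min, the first at the start | the portions of starting complex follow each other after 1.0 min, the first at the start | the portions of starting complex follow each other after 1.0 min, the first at the start | the portions of starting complex follow each other after 1.0 min, the first at the start |
| time |  |  | 2.0 min | 2.0 min | 2.0 min | 2.0 min |

| run | time / min | complex with one exchanged / % | starting complex / % |
|---|---|---|---|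
| autumn | 1.33 | 5.8 | 94.0 |
| autumn | 3.00 | 10.8 | 87.1 |
| autumn | 5.00 | 12.0 | 83.5 |
| autumn | 6.00 | 12.4 | 82.1 |
| autumn | 8.00 | 11.5 | 81.9 |
| midnight | 0.333 | 10.3 | 34.2 |
| midnight | 0.417 | 11.2 | 32.8 |
| midnight | 0.833 | 11.3 | 30.1 |
| midnight | 1.33 | 17.9 | 72.2 |
| midnight | 3.00 | 19.5 | 66.9 |

(readings scatter by 0.3 percentage points)



* the flasks put in order of amount of complex with one exchanged, in percent of the starting complex charged, best first, at 2.0 min (Saturday's / Thursday's / Tuesday's / Monday's)
* the amount of complex with one exchanged, in percent of the starting complex charged of the flask you put first, at 2.0 min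
* the amount of complex with one exchanged, in percent of the starting complex charged of the flask you put last, at 2.0 min

**Main step.** Take the first exchange by itself, reversible, and set its forward rate against its back rate at one moment. The amount of complex with one exchanged over the amount of starting complex, the split, climbs while forward beats back and stops where they match. Autumn's split reads 0.144 at 5.00 min and 0.140 at 8.00 min, so these two readings show no further climb, and midnight's last reading gives 0.291. Carry that growth evenly per degree in the logarithm, and the warm split, the same ratio reckoned for 25 °C, comes to 0.504, while −5 °C gets 0.169. With these two forms sharing the complex, my own reckoning gives 33.5% warm and 14.4% cold.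

**Second exchange.** Add the shortfall in the balance, which I read as complex with two exchanged: 13.6% at midnight's end and 6.60% at autumn's. Taking those shares off lowers my numbers to 29.0% and 13.5%.

**Second portion.** Add the fresh portion last. Midnight's split falls from 0.375 to 0.248 across it, then climbs again, so the asked moment may sit somewhat lower. The two runs mix charge with temperature, so I leave each pair unranked.

**The forecast.** It gives Saturday's > Thursday's > Tuesday's > Monday's, with 21.5% first and 12% last, holding that at 25 °C “both flasks nearly reach equilibrium”. Its top stands below my 29.0%.

**The result.** The flasks give Saturday's > Thursday's > Monday's > Tuesday's, with Saturday's at 34.8% and Tuesday's at 10.6%.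

    starting complex + incoming ligand ⇌ leaving ligand + complex with one exchanged (K = 1.60, k = 7.00 L mol⁻¹ s⁻¹, Ea = 41.0 kJ mol⁻¹, ΔH = 36.0 kJ mol⁻¹)
    complex with one exchanged + incoming ligand ⇌ leaving ligand + complex with two exchanged (K = 0.630, k = 12.0 L mol⁻¹ s⁻¹, Ea = 46.0 kJ mol⁻¹, ΔH = −48.0 kJ mol⁻¹)
    leaving ligand → by-product carried off (k = 0.0270 s⁻¹, Ea = 72.0 kJ mol⁻¹)
    incoming ligand ⇌ dormant form (K = 0.870, k = 0.0170 s⁻¹, Ea = 83.0 kJ mol⁻¹, ΔH = 30.0 kJ mol⁻¹)
    (constants at 25 °C)

**The split again.** Divide Saturday's amounts at 2.00 min: its split is 0.633, above the reckoned 0.504. Tuesday's flask shows the back rate at work: take away the undoing of leaving ligand + complex with one exchanged into starting complex + incoming ligand, which is one part of what holds that flask down, and its complex with one exchanged stands at 29.1% instead of 10.6%. Now divide the further flask, like Saturday's but with 1.20 equiv of incoming ligand: its split is 1.15, above 0.504 and above one, and complex with one exchanged, at 42.0%, exceeds starting complex, at 36.5%.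

Readings and results stem from a simulated flask with made-up constants; the scatter is artificial.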